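**Retrosynthetic overview**

- The target is a 1,4-bis(indol-3-yl)-2,3,5,6-tetramethoxybenzene whose two indoles differ only at C5 (OMe against OH). The methoxyindole is bought and attached by Suzuki–Miyaura coupling; the hydroxyindole is built on the central ring.
- Feature the plan rests on: in the hydroxyindole the C5–OH is para to C7a–N1 within the benzo ring, C3 carries the central aryl ring and C4 is H. This is the 1,4-relationship of the ring oxygen (at furan C5) to the nitrogen-bearing C2 of a 2-aminofuran.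
- Key disconnection: C3a–C7a and C4–C5, an intramolecular furan Diels–Alder reaction of an N-Boc-N-(2-furyl)amine tethered through N1–C2H2–C3(OH)(Ar) to a terminal alkyne.
- Precursor assembly: carbinol C3–C≡CH bond by ethynyl Grignard addition; aryl–C(=O) bond from the aryllithium and an N-methoxy-N-methylamide; aryl–indolyl bond by mono-Suzuki coupling on the dibromide; N–CH2 bond by carbamate alkylation.
- Ring order: central benzene and methoxyindole are purchased; the pyrrole and benzo rings of the hydroxyindole both form in step 10; N-detosylation ends the route.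

Key step: step 10

Remark on the chemistry: the target has no stereocentre, and each aryl–indolyl axis is flanked by two identical methoxy groups on the central ring, so no axial chirality arises. The carbinol centre of the precursor is carried as the racemate and is erased in the key step.

**Route**

Step 1
Reactants: 1 2-furoic acid
Product: 4 tert-butyl N-(furan-2-yl)carbamate, via furan-2-carbonyl azide 2 (not isolated), via 2-isocyanatofuran 3 (not isolated)
Conditions: DPPA, Et3N, t-BuOH, reflux
Reagents that add atoms: diphenylphosphoryl azide, [N-]=[N+]=NP(=O)(Oc1ccccc1)Oc1ccccc1; tert-butanol, CC(C)(C)O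
Why: Curtius rearrangement, in which the acyl azide loses N2 on heating and the isocyanate is trapped by tert-butanol to give the carbamate, a stable form of the otherwise labile 2-aminofuran.

Step 2
Reactants: 4 tert-butyl N-(furan-2-yl)carbamate; 5 2-bromo-N-methoxy-N-methylacetamide
Product: 6 tert-butyl N-(furan-2-yl)-N-{2-[methoxy(methyl)amino]-2-oxoethyl}carbamate
Conditions: NaH, DMF, 0 °C; then 5, 0 °C to rt
Reagents that add atoms: 2-bromo-N-methoxy-N-methylacetamide (5), CON(C)C(=O)CBr
Why: N-alkylation (SN2) of the sodium salt of the carbamate by a reactive alpha-bromo amide, the N-methoxy-N-methylamide being inert to the carbamate anion.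

Step 3
Reactants: 7 5-methoxyindole
Product: 8 5-methoxy-1-(4-methylbenzenesulfonyl)indole
Conditions: NaH, DMF, 0 °C; TsCl, rt
Reagents that add atoms: 4-methylbenzenesulfonyl chloride, Cc1ccc(cc1)S(Cl)(=O)=O
Why: N-sulfonylation of the indolyl anion, which removes the acidic N–H before the organolithium step and stabilises the later C3 boronate against protodeboronation.

Step 4
Reactants: 8 5-methoxy-1-(4-methylbenzenesulfonyl)indole
Product: 9 3-bromo-5-methoxy-1-(4-methylbenzenesulfonyl)indole
Conditions: Br2 (1.05 equiv), CH2Cl2, 0 °C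
Reagents that add atoms: bromine, BrBr
Why: Electrophilic aromatic bromination at C3, the enamide carbon and most nucleophilic position of an N-sulfonylindole.

Step 5
Reactants: 9 3-bromo-5-methoxy-1-(4-methylbenzenesulfonyl)indole; 10 bis(pinacolato)diboron
Product: 11 5-methoxy-1-(4-methylbenzenesulfonyl)-3-(4,4,5,5-tetramethyl-1,3,2-dioxaborolan-2-yl)indole
Conditions: PdCl2(dppf) (5 mol %), KOAc, 1,4-dioxane, 90 °C
Reagents that add atoms: bis(pinacolato)diboron (10), CC1(C)OB(OC1(C)C)B1OC(C)(C)C(C)(C)O1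
Why: Miyaura borylation, in which oxidative addition of the C3–Br bond is followed by acetate-assisted transmetalation with the diboron reagent and reductive elimination.

Step 6
Reactants: 12 1,2,4,5-tetramethoxybenzene
Product: 13 1,4-dibromo-2,3,5,6-tetramethoxybenzene
Conditions: Br2 (2.2 equiv), CH2Cl2, 0 °C to rt
Reagents that add atoms: bromine, BrBr
Why: Twofold electrophilic aromatic bromination at the only two free positions of a very electron-rich arene, each ortho to two methoxy groups.

Step 7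
Reactants: 13 1,4-dibromo-2,3,5,6-tetramethoxybenzene (3 equiv); 11 5-methoxy-1-(4-methylbenzenesulfonyl)-3-(4,4,5,5-tetramethyl-1,3,2-dioxaborolan-2-yl)indole
Product: 14 3-(4-bromo-2,3,5,6-tetramethoxyphenyl)-5-methoxy-1-(4-methylbenzenesulfonyl)indole
Conditions: Pd(OAc)2 (5 mol %), SPhos (10 mol %), K3PO4, toluene–H2O, 90 °C
Reagents that add atoms: none
Why: Suzuki–Miyaura coupling with a bulky electron-rich biaryl phosphine suited to a di-ortho-substituted bromide, the threefold excess of the cheap, recoverable dibromide holding the reaction at the mono-coupled stage.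

Step 8
Reactants: 14 3-(4-bromo-2,3,5,6-tetramethoxyphenyl)-5-methoxy-1-(4-methylbenzenesulfonyl)indole; 6 tert-butyl N-(furan-2-yl)-N-{2-[methoxy(methyl)amino]-2-oxoethyl}carbamate
Product: 16 tert-butyl N-(furan-2-yl)-N-{2-oxo-2-[2,3,5,6-tetramethoxy-4-(5-methoxy-1-(4-methylbenzenesulfonyl)indol-3-yl)phenyl]ethyl}carbamate, via aryllithium 15 (not isolated)
Conditions: n-BuLi (1.05 equiv), THF, −78 °C, 15 min; then 6, −78 to 0 °C; aqueous work-up
Reagents that add atoms: none
Why: Bromine–lithium exchange, which at −78 °C should be faster than deprotonation at indole C2, followed by acylation of the aryllithium with the N-methoxy-N-methylamide, whose chelated tetrahedral adduct prevents a second addition.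

Step 9
Reactants: 16 tert-butyl N-(furan-2-yl)-N-{2-oxo-2-[2,3,5,6-tetramethoxy-4-(5-methoxy-1-(4-methylbenzenesulfonyl)indol-3-yl)phenyl]ethyl}carbamate; 17 ethynylmagnesium bromide
Product: 18 racemic tert-butyl N-(furan-2-yl)-N-{2-hydroxy-2-[2,3,5,6-tetramethoxy-4-(5-methoxy-1-(4-methylbenzenesulfonyl)indol-3-yl)phenyl]but-3-yn-1-yl}carbamate
Conditions: HC≡CMgBr (3 equiv), THF, −20 to 0 °C; cold aqueous quench
Reagents that add atoms: ethynylmagnesium bromide (17), C#C[Mg]Br
Why: 1,2-addition of a small, weakly basic alkynyl Grignard reagent to the alpha-amino ketone, giving the tertiary carbinol as a racemate, which suffices because this centre becomes sp2 C3 in step 10.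

Step 10
Reactants: 18 racemic tert-butyl N-(furan-2-yl)-N-{2-hydroxy-2-[2,3,5,6-tetramethoxy-4-(5-methoxy-1-(4-methylbenzenesulfonyl)indol-3-yl)phenyl]but-3-yn-1-yl}carbamate
Product: 22 3-[2,3,5,6-tetramethoxy-4-(5-methoxy-1-(4-methylbenzenesulfonyl)indol-3-yl)phenyl]-1H-indol-5-ol, via oxanorbornadiene cycloadduct 19 (not isolated), via N-Boc indoline-3,5-diol 20 (not isolated), via N-Boc 5-hydroxyindole 21 (not isolated)
Conditions: o-dichlorobenzene (0.05 M), 180 °C, microwave, sealed vessel, argon, 30 min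
Reagents that add atoms: none
Why: Heating brings the furan diene (nitrogen-bearing C2 and C5) over the tethered terminal alkyne in an intramolecular [4+2] cycloaddition, the known reaction type of N-Boc-N-furyl aminomethyl alkynyl carbinols, to give oxanorbornadiene 19 with the new bonds C3a–C7a and C4–C5. The five-membered ring closes as the tether ring (N1–C2–C3 linking furan C2 to the internal alkyne carbon) and the six-membered carbocycle is the cycloaddition ring itself, so both rings arise in one concerted event. The nitrogen lone pair then pushes the bridging oxygen off C7a, the resulting dienyl cation–alkoxide loses the C5 proton to give the phenol of 20, the tertiary benzylic carbinol eliminates water across C2–C3 to give indole 21, and the indole N-Boc group fragments thermally to isobutene and CO2. The bridgehead centres of 19 and the carbinol centre all disappear on aromatisation, so no stereocontrol is needed. The step needs regiocontrol (oxygen at C5, aryl at C3, hydrogen at C4), which the tether enforces because the nitrogen-bearing furan carbon can reach only the internal alkyne carbon. It also needs cycloaddition to outrun thermal Boc loss, which the fully substituted carbinol carbon in the tether favours by holding the alkyne over the furan.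

Step 11
Reactants: 22 3-[2,3,5,6-tetramethoxy-4-(5-methoxy-1-(4-methylbenzenesulfonyl)indol-3-yl)phenyl]-1H-indol-5-ol
Product: 23 3-[2,3,5,6-tetramethoxy-4-(5-methoxy-1H-indol-3-yl)phenyl]-1H-indol-5-ol (target)
Conditions: Mg turnings (excess), MeOH, rt, sonication, argon; NH4Cl work-up
Reagents that add atoms: none
Why: Reductive N–S cleavage by electron transfer from magnesium in methanol (dissolving-metal desulfonylation), which leaves the aryl methyl ethers, the phenol and both indole rings untouched.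

**Compound list**

1 | 2-furoic acid | OC(=O)c1ccco1 | starting material
2 | furan-2-carbonyl azide | [N-]=[N+]=NC(=O)c1ccco1 | intermediate
3 | 2-isocyanatofuran | O=C=Nc1ccco1 | intermediate
4 | tert-butyl N-(furan-2-yl)carbamate | CC(C)(C)OC(=O)Nc1ccco1 | intermediate
5 | 2-bromo-N-methoxy-N-methylacetamide | CON(C)C(=O)CBr | starting material
6 | tert-butyl N-(furan-2-yl)-N-{2-[methoxy(methyl)amino]-2-oxoethyl}carbamate | CON(C)C(=O)CN(C(=O)OC(C)(C)C)c1ccco1 | intermediate
7 | 5-methoxyindole | COc1ccc2[nH]ccc2c1 | starting material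
8 | 5-methoxy-1-(4-methylbenzenesulfonyl)indole | COc1ccc2c(c1)ccn2S(=O)(=O)c1ccc(C)cc1 | intermediate
9 | 3-bromo-5-methoxy-1-(4-methylbenzenesulfonyl)indole | COc1ccc2c(c1)c(Br)cn2S(=O)(=O)c1ccc(C)cc1 | intermediate
10 | bis(pinacolato)diboron | CC1(C)OB(OC1(C)C)B1OC(C)(C)C(C)(C)O1 | starting material
11 | 5-methoxy-1-(4-methylbenzenesulfonyl)-3-(4,4,5,5-tetramethyl-1,3,2-dioxaborolan-2-yl)indole | COc1ccc2c(c1)c(cn2S(=O)(=O)c1ccc(C)cc1)B1OC(C)(C)C(C)(C)O1 | intermediate
12 | 1,2,4,5-tetramethoxybenzene | COc1cc(OC)c(OC)cc1OC | starting material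
13 | 1,4-dibromo-2,3,5,6-tetramethoxybenzene | COc1c(Br)c(OC)c(OC)c(Br)c1OC | intermediate
14 | 3-(4-bromo-2,3,5,6-tetramethoxyphenyl)-5-methoxy-1-(4-methylbenzenesulfonyl)indole | COc1ccc2c(c1)c(cn2S(=O)(=O)c1ccc(C)cc1)-c1c(OC)c(OC)c(Br)c(OC)c1OC | intermediate
15 | [2,3,5,6-tetramethoxy-4-(5-methoxy-1-(4-methylbenzenesulfonyl)indol-3-yl)phenyl]lithium | COc1ccc2c(c1)c(cn2S(=O)(=O)c1ccc(C)cc1)-c1c(OC)c(OC)c([Li])c(OC)c1OC | intermediate
16 | tert-butyl N-(furan-2-yl)-N-{2-oxo-2-[2,3,5,6-tetramethoxy-4-(5-methoxy-1-(4-methylbenzenesulfonyl)indol-3-yl)phenyl]ethyl}carbamate | COc1ccc2c(c1)c(cn2S(=O)(=O)c1ccc(C)cc1)-c1c(OC)c(OC)c(C(=O)CN(C(=O)OC(C)(C)C)c2ccco2)c(OC)c1OC | intermediate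
17 | ethynylmagnesium bromide | C#C[Mg]Br | starting material
18 | racemic tert-butyl N-(furan-2-yl)-N-{2-hydroxy-2-[2,3,5,6-tetramethoxy-4-(5-methoxy-1-(4-methylbenzenesulfonyl)indol-3-yl)phenyl]but-3-yn-1-yl}carbamate | COc1ccc2c(c1)c(cn2S(=O)(=O)c1ccc(C)cc1)-c1c(OC)c(OC)c(C(O)(C#C)CN(C(=O)OC(C)(C)C)c2ccco2)c(OC)c1OC | intermediate
19 | tert-butyl 3-hydroxy-3-[2,3,5,6-tetramethoxy-4-(5-methoxy-1-(4-methylbenzenesulfonyl)indol-3-yl)phenyl]-2,3-dihydro-5H-5,7a-epoxyindole-1-carboxylate (racemic, mixture of diastereomers) | CC(C)(C)OC(=O)N1CC(O)(c2c(OC)c(OC)c(-c3cn(S(=O)(=O)c4ccc(C)cc4)c4ccc(OC)cc34)c(OC)c2OC)C2=CC3C=CC12O3 | intermediate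
20 | racemic tert-butyl 3,5-dihydroxy-3-[2,3,5,6-tetramethoxy-4-(5-methoxy-1-(4-methylbenzenesulfonyl)indol-3-yl)phenyl]-2,3-dihydroindole-1-carboxylate | CC(C)(C)OC(=O)N1CC(O)(c2c(OC)c(OC)c(-c3cn(S(=O)(=O)c4ccc(C)cc4)c4ccc(OC)cc34)c(OC)c2OC)c2cc(O)ccc12 | intermediate
21 | tert-butyl 5-hydroxy-3-[2,3,5,6-tetramethoxy-4-(5-methoxy-1-(4-methylbenzenesulfonyl)indol-3-yl)phenyl]indole-1-carboxylate | CC(C)(C)OC(=O)n1cc(-c2c(OC)c(OC)c(-c3cn(S(=O)(=O)c4ccc(C)cc4)c4ccc(OC)cc34)c(OC)c2OC)c2cc(O)ccc12 | intermediate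
22 | 3-[2,3,5,6-tetramethoxy-4-(5-methoxy-1-(4-methylbenzenesulfonyl)indol-3-yl)phenyl]-1H-indol-5-ol | COc1ccc2c(c1)c(cn2S(=O)(=O)c1ccc(C)cc1)-c1c(OC)c(OC)c(-c2c[nH]c3ccc(O)cc23)c(OC)c1OC | intermediate
23 | 3-[2,3,5,6-tetramethoxy-4-(5-methoxy-1H-indol-3-yl)phenyl]-1H-indol-5-ol | COc1ccc2[nH]cc(-c3c(OC)c(OC)c(-c4c[nH]c5ccc(O)cc45)c(OC)c3OC)c2c1 | target

**Step count and risks**

Total steps: 11. Longest linear sequence: 8 steps (5-methoxyindole, steps 3, 4, 5, 7, 8, 9, 10, 11).

Steps most likely to fail: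

1. Step 10. The cycloaddition onto an unactivated terminal alkyne, next to a carbinol carbon bearing a di-ortho-substituted aryl group, may be slower than thermal loss of the Boc group or ionisation of the tertiary propargylic alcohol, so the aminofuran could decompose before the rings close. Fallback, from bromide 14 and returning at target 23: the hydroxyindole is not built but coupled. Commercial 5-(benzyloxy)indole (C(Oc1ccc2[nH]ccc2c1)c1ccccc1) is N-sulfonylated as in step 3 to 5-(benzyloxy)-1-(4-methylbenzenesulfonyl)indole F1, brominated as in step 4 to 3-bromo-5-(benzyloxy)-1-(4-methylbenzenesulfonyl)indole F2, and borylated as in step 5 to 5-(benzyloxy)-1-(4-methylbenzenesulfonyl)-3-(4,4,5,5-tetramethyl-1,3,2-dioxaborolan-2-yl)indole F3. Suzuki–Miyaura coupling of F3 (excess) with 14 under the conditions of step 7 should give the bis(N-sulfonylindolyl) benzyl ether F4. Hydrogenolysis (H2, Pd/C, EtOAc–MeOH) should give the bis(N-sulfonyl) phenol F5, and Mg in MeOH as in step 11 then removes both sulfonyl groups to reach 23.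

2. Step 9. The acetylide may deprotonate the ketone at the CH2 between carbonyl and carbamate nitrogen, and the two ortho methoxy groups shield the carbonyl, so ketone could be returned. The magnesium alkoxide, once formed, may also take the Boc group over from nitrogen or close to an oxazolidinone if the mixture warms. Fallback, from aryllithium 15 (made from 14 as in step 8) and returning at 18: the carbinol is made with reversed roles, a non-enolisable ynone as electrophile and the aminomethyl carbanion as nucleophile. Acylation of 15 with N-methoxy-N-methyl-3-(trimethylsilyl)prop-2-ynamide (CON(C)C(=O)C#C[Si](C)(C)C) should give 1-[2,3,5,6-tetramethoxy-4-(5-methoxy-1-(4-methylbenzenesulfonyl)indol-3-yl)phenyl]-3-(trimethylsilyl)prop-2-yn-1-one F6. Carbamate 4 is alkylated (NaH, DMF) with tributyl(iodomethyl)stannane (CCCC[Sn](CCCC)(CCCC)CI) to tert-butyl N-(furan-2-yl)-N-[(tributylstannyl)methyl]carbamate F7. Tin–lithium exchange (n-BuLi, THF, −78 °C) gives tert-butyl N-(furan-2-yl)-N-(lithiomethyl)carbamate F8, which should add 1,2 to F6 at −78 °C to give the silylated alkynol tert-butyl N-(furan-2-yl)-N-{2-hydroxy-2-[2,3,5,6-tetramethoxy-4-(5-methoxy-1-(4-methylbenzenesulfonyl)indol-3-yl)phenyl]-4-(trimethylsilyl)but-3-yn-1-yl}carbamate F9. K2CO3 in MeOH removes the silyl group to give 18.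

3. Step 8. Proton transfer from indole C2–H, or attack at the sulfonyl group, may compete with bromine–lithium exchange, and the hindered aryllithium may deprotonate amide 6 instead of adding to it. Fallback, from dibromide 13 and returning at 16: the order of the two bond formations is reversed so that no N-sulfonylindole is present when the organolithium is generated. Mono bromine–lithium exchange of 13 (n-BuLi, 1.0 equiv, THF, −78 °C) gives (4-bromo-2,3,5,6-tetramethoxyphenyl)lithium F10, which is acylated with 6 to tert-butyl N-[2-(4-bromo-2,3,5,6-tetramethoxyphenyl)-2-oxoethyl]-N-(furan-2-yl)carbamate F11. Suzuki–Miyaura coupling of F11 with boronate 11 under the conditions of step 7 should then give ketone 16; this order also removes the need for an excess of dibromide in the coupling.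

**Further compounds**

F1 | step 10 | 5-(benzyloxy)-1-(4-methylbenzenesulfonyl)indole | Cc1ccc(cc1)S(=O)(=O)n1ccc2cc(OCc3ccccc3)ccc12
F2 | step 10 | 3-bromo-5-(benzyloxy)-1-(4-methylbenzenesulfonyl)indole | Cc1ccc(cc1)S(=O)(=O)n1cc(Br)c2cc(OCc3ccccc3)ccc12
F3 | step 10 | 5-(benzyloxy)-1-(4-methylbenzenesulfonyl)-3-(4,4,5,5-tetramethyl-1,3,2-dioxaborolan-2-yl)indole | Cc1ccc(cc1)S(=O)(=O)n1cc(B2OC(C)(C)C(C)(C)O2)c2cc(OCc3ccccc3)ccc12
F4 | step 10 | 5-(benzyloxy)-1-(4-methylbenzenesulfonyl)-3-[2,3,5,6-tetramethoxy-4-(5-methoxy-1-(4-methylbenzenesulfonyl)indol-3-yl)phenyl]indole | COc1ccc2c(c1)c(cn2S(=O)(=O)c1ccc(C)cc1)-c1c(OC)c(OC)c(-c2cn(S(=O)(=O)c3ccc(C)cc3)c3ccc(OCc4ccccc4)cc23)c(OC)c1OC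
F5 | step 10 | 1-(4-methylbenzenesulfonyl)-3-[2,3,5,6-tetramethoxy-4-(5-methoxy-1-(4-methylbenzenesulfonyl)indol-3-yl)phenyl]indol-5-ol | COc1ccc2c(c1)c(cn2S(=O)(=O)c1ccc(C)cc1)-c1c(OC)c(OC)c(-c2cn(S(=O)(=O)c3ccc(C)cc3)c3ccc(O)cc23)c(OC)c1OC
F6 | step 9 | 1-[2,3,5,6-tetramethoxy-4-(5-methoxy-1-(4-methylbenzenesulfonyl)indol-3-yl)phenyl]-3-(trimethylsilyl)prop-2-yn-1-one | COc1ccc2c(c1)c(cn2S(=O)(=O)c1ccc(C)cc1)-c1c(OC)c(OC)c(C(=O)C#C[Si](C)(C)C)c(OC)c1OC
F7 | step 9 | tert-butyl N-(furan-2-yl)-N-[(tributylstannyl)methyl]carbamate | CCCC[Sn](CCCC)(CCCC)CN(C(=O)OC(C)(C)C)c1ccco1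
F8 | step 9 | tert-butyl N-(furan-2-yl)-N-(lithiomethyl)carbamate | [Li]CN(C(=O)OC(C)(C)C)c1ccco1
F9 | step 9 | racemic tert-butyl N-(furan-2-yl)-N-{2-hydroxy-2-[2,3,5,6-tetramethoxy-4-(5-methoxy-1-(4-methylbenzenesulfonyl)indol-3-yl)phenyl]-4-(trimethylsilyl)but-3-yn-1-yl}carbamate | COc1ccc2c(c1)c(cn2S(=O)(=O)c1ccc(C)cc1)-c1c(OC)c(OC)c(C(O)(C#C[Si](C)(C)C)CN(C(=O)OC(C)(C)C)c2ccco2)c(OC)c1OC
F10 | step 8 | (4-bromo-2,3,5,6-tetramethoxyphenyl)lithium | COc1c([Li])c(OC)c(OC)c(Br)c1OC
F11 | step 8 | tert-butyl N-[2-(4-bromo-2,3,5,6-tetramethoxyphenyl)-2-oxoethyl]-N-(furan-2-yl)carbamate | COc1c(Br)c(OC)c(OC)c(C(=O)CN(C(=O)OC(C)(C)C)c2ccco2)c1OC
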